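**Retrosynthetic overview**
- Key disconnection: the C3–C4 bond of the target (undecenoic acid numbering), made by a nickel-electrocatalytic decarboxylative alkyl–alkyl coupling of fragment 11 (C1–C3 plus the furan arm) with fragment 17 (C4–C11).
- Fragment 11: from (R)-cyclohex-3-ene-1-carboxylic acid by ozonolysis/reduction/γ-lactonisation, photochemical deoxygenative furylation, oxidation to the succinic acid and regioselective anhydride opening with N-hydroxyphthalimide.
- Fragment 17: from (R)-3-hydroxyoxolan-2-one by HBr/MeOH opening, triflation and invertive ZnCl2-catalysed Grignard coupling.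
- Rings: no ring of the target is built (the furan is bought); a γ-lactone (step 1) and then a succinic anhydride (step 4) are transient rings, both opened again.
- Stereocentres: C2 is the bought centre of 1, carried through unchanged; C6 is the bought centre of 12 after one clean SN2 inversion.

Assumption: (R)-cyclohex-3-ene-1-carboxylic acid and (R)-3-hydroxyoxolan-2-one (α-hydroxy-γ-butyrolactone) are bought as single enantiomers; 3-bromofuran and 5-bromo-2-methylpent-2-ene are bought achiral materials.

**Route**

Step 1
Reactants: 1 (R)-cyclohex-3-ene-1-carboxylic acid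
Product: 4 (3R)-3-(3-hydroxypropyl)oxolan-2-one, via ozonide 2 (not isolated), via diol acid 3 (not isolated)
Conditions: O3, CH2Cl2, −78 °C; NaBH4, MeOH, −78 °C → rt; 1 M HCl, then TsOH (cat.), CH2Cl2, rt
Reagents that add atoms: ozone, [O-][O+]=O
Why: Reductive ozonolysis gives the diol acid, and acid-catalysed lactonisation closes only the favoured five-membered lactone onto the two-carbon arm, which tells the two arms apart while the bought stereocentre (future C2) is untouched.

Step 2
Reactants: 4 (3R)-3-(3-hydroxypropyl)oxolan-2-one; 5 3-bromofuran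
Product: 7 (3R)-3-[3-(furan-3-yl)propyl]oxolan-2-one, via alkoxybenzoxazoline adduct 6 (not isolated)
Conditions: 5,7-di-tert-butyl-3-phenylbenzoxazolium tetrafluoroborate, pyridine, MTBE, rt; then 5 (2 equiv), Ir(ppy)2(dtbbpy)PF6 (1.5 mol%), NiBr2(dtbbpy) (5 mol%), quinuclidine, DMA, 450 nm LEDs, rt
Reagents that add atoms: none
Why: This is the known metallaphotoredox deoxygenative arylation of alcohols, in which photocatalytic oxidation and β-scission of the alcohol–benzoxazolium adduct release the primary alkyl radical that the NiBr2(dtbbpy) cycle joins to 3-bromofuran, leaving the lactone and its stereocentre alone.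

Step 3
Reactants: 7 (3R)-3-[3-(furan-3-yl)propyl]oxolan-2-one
Product: 9 (2R)-2-[3-(furan-3-yl)propyl]butanedioic acid, via lithium hydroxy carboxylate 8 (not isolated)
Conditions: LiOH, THF/H2O, 0 °C; then TEMPO (20 mol%), PhI(OAc)2 (2.5 equiv), MeCN/H2O, 0 °C → rt
Reagents that add atoms: lithium hydroxide, [Li+].[OH-]; water, O
Why: Saponification unmasks the primary alcohol, which the oxoammonium oxidation (TEMPO/PhI(OAc)2) takes through the aldehyde hydrate to the acid under mild conditions that a 3-alkylfuran should survive, and the α-centre of a carboxylate does not epimerise.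

Step 4
Reactants: 9 (2R)-2-[3-(furan-3-yl)propyl]butanedioic acid
Product: 11 (2R)-4-[(1,3-dioxoisoindol-2-yl)oxy]-2-[3-(furan-3-yl)propyl]-4-oxobutanoic acid, via cyclic anhydride 10 (not isolated)
Conditions: Ac2O, 60 °C, evaporate; then N-hydroxyphthalimide, DMAP (5 mol%), CH2Cl2, −20 → 0 °C
Reagents that add atoms: N-hydroxyphthalimide, O=C1c2ccccc2C(=O)N1O
Why: Dehydration gives the five-membered anhydride, which N-hydroxyphthalimide opens at the less hindered CH2-flanked carbonyl (regioselective anhydride alcoholysis, reversible through the anhydride so the less crowded activated ester is also the more stable one), so only the unbranched carboxyl becomes redox-active and the branched one stays free.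

Step 5
Reactants: 12 (3R)-3-hydroxyoxolan-2-one
Product: 13 methyl (2R)-4-bromo-2-hydroxybutanoate
Conditions: HBr (gas), MeOH, 0 °C → rt
Reagents that add atoms: hydrogen bromide, Br; methanol, CO
Why: This is the classical HBr/alcohol opening of a γ-butyrolactone (bromide SN2 at the O–CH2 carbon plus Fischer esterification); the carbinol carbon next to the carbonyl is not substituted and keeps its configuration.

Step 6
Reactants: 13 methyl (2R)-4-bromo-2-hydroxybutanoate
Product: 14 methyl (2R)-4-bromo-2-[(trifluoromethanesulfonyl)oxy]butanoate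
Conditions: Tf2O, 2,6-lutidine, CH2Cl2, −78 °C
Reagents that add atoms: trifluoromethanesulfonic anhydride, O=S(=O)(OS(=O)(=O)C(F)(F)F)C(F)(F)F
Why: O-triflation of an α-hydroxy ester with a hindered base at low temperature breaks no bond to the stereocentre.

Step 7
Reactants: 14 methyl (2R)-4-bromo-2-[(trifluoromethanesulfonyl)oxy]butanoate; 15 5-bromo-2-methylpent-2-ene
Product: 17 methyl (2S)-2-(2-bromoethyl)-6-methylhept-5-enoate, via homoprenyl Grignard reagent 16 (not isolated)
Conditions: 15, Mg, THF, rt; then 14, ZnCl2 (10 mol%), THF, −20 → 0 °C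
Reagents that add atoms: none
Why: This is the known ZnCl2-catalysed enantiospecific sp3–sp3 coupling of α-hydroxy ester triflates with Grignard reagents, in which the triorganozincate displaces triflate by SN2 with inversion faster than it attacks the methyl ester or the primary bromide, so the bought (R) centre becomes the (S) centre of 17 (C6 of the target, R there).

Step 8
Reactants: 11 (2R)-4-[(1,3-dioxoisoindol-2-yl)oxy]-2-[3-(furan-3-yl)propyl]-4-oxobutanoic acid; 17 methyl (2S)-2-(2-bromoethyl)-6-methylhept-5-enoate
Product: 20 (2S,6R)-2-[3-(furan-3-yl)propyl]-6-(methoxycarbonyl)-10-methylundec-9-enoic acid, via silyl ester 18 (not isolated), via coupled silyl ester 19 (not isolated)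
Conditions: 11, MTBSTFA, DMF, rt; then 17 (1.5 equiv), NiCl2(glyme) (20 mol%), 4,4′,4″-tri-tert-butyl-2,2′:6′,2″-terpyridine (22 mol%), NaI, DMF, undivided cell, Mg anode, RVC cathode, constant current (about 2.5 F/mol), rt; then aqueous citric acid
Reagents that add atoms: none
Why: Proposed new method: a nickel-electrocatalytic decarboxylative cross-electrophile coupling of a succinate-derived N-acyloxyphthalimide with an unactivated primary alkyl bromide, in which cathodically formed low-valent nickel–terpyridine transfers one electron to the redox-active ester of 18 (far easier to reduce than the C–Br bond) to release phthalimide anion, CO2 and the primary C3 radical, while zerovalent or monovalent nickel adds oxidatively to 17, and capture of the radical by the alkylnickel bromide gives a dialkyl trivalent nickel that reductively eliminates the C3–C4 bond; the closest known reaction types are the nickel-electrocatalytic doubly decarboxylative C(sp3)–C(sp3) coupling of two redox-active esters and nickel-catalysed reductive couplings of such esters with organic halides; the radical is placed on fragment 11 because a radical next to C6 would be a fast 5-hexenyl cyclisation clock, the transient silyl ester prevents proton reduction and re-closure to the anhydride, and both stereocentres lie beta to the reacting carbons and are untouched.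

**Compound list**
1 | (R)-cyclohex-3-ene-1-carboxylic acid | OC(=O)[C@@H]1CCC=CC1 | starting material
2 | (3R)-7,8,9-trioxabicyclo[4.2.1]nonane-3-carboxylic acid (ozonide of 1, bridgeheads undefined) | OC(=O)[C@@H]1CCC2OOC(C1)O2 | intermediate
3 | (2R)-5-hydroxy-2-(2-hydroxyethyl)pentanoic acid | OC(=O)[C@@H](CCO)CCCO | intermediate
4 | (3R)-3-(3-hydroxypropyl)oxolan-2-one | O=C1OCC[C@H]1CCCO | intermediate
5 | 3-bromofuran | Brc1ccoc1 | starting material
6 | (3R)-3-{3-[(5,7-di-tert-butyl-3-phenyl-2,3-dihydro-1,3-benzoxazol-2-yl)oxy]propyl}oxolan-2-one (acetal carbon undefined) | O=C1OCC[C@H]1CCCOC1Oc2c(C(C)(C)C)cc(C(C)(C)C)cc2N1c1ccccc1 | intermediate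
7 | (3R)-3-[3-(furan-3-yl)propyl]oxolan-2-one | O=C1OCC[C@H]1CCCc1ccoc1 | intermediate
8 | lithium (2R)-5-(furan-3-yl)-2-(2-hydroxyethyl)pentanoate | [Li+].[O-]C(=O)[C@@H](CCO)CCCc1ccoc1 | intermediate
9 | (2R)-2-[3-(furan-3-yl)propyl]butanedioic acid | OC(=O)C[C@@H](CCCc1ccoc1)C(=O)O | intermediate
10 | (3R)-3-[3-(furan-3-yl)propyl]oxolane-2,5-dione | O=C1C[C@@H](CCCc2ccoc2)C(=O)O1 | intermediate
11 | (2R)-4-[(1,3-dioxoisoindol-2-yl)oxy]-2-[3-(furan-3-yl)propyl]-4-oxobutanoic acid | O=C(C[C@@H](CCCc1ccoc1)C(=O)O)ON1C(=O)c2ccccc2C1=O | intermediate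
12 | (3R)-3-hydroxyoxolan-2-one | O=C1[C@H](O)CCO1 | starting material
13 | methyl (2R)-4-bromo-2-hydroxybutanoate | COC(=O)[C@H](O)CCBr | intermediate
14 | methyl (2R)-4-bromo-2-[(trifluoromethanesulfonyl)oxy]butanoate | COC(=O)[C@H](OS(=O)(=O)C(F)(F)F)CCBr | intermediate
15 | 5-bromo-2-methylpent-2-ene | CC(C)=CCCBr | starting material
16 | (4-methylpent-3-en-1-yl)magnesium bromide | CC(C)=CCC[Mg]Br | intermediate
17 | methyl (2S)-2-(2-bromoethyl)-6-methylhept-5-enoate | COC(=O)[C@@H](CCC=C(C)C)CCBr | intermediate
18 | tert-butyldimethylsilyl (2R)-4-[(1,3-dioxoisoindol-2-yl)oxy]-2-[3-(furan-3-yl)propyl]-4-oxobutanoate | O=C(C[C@@H](CCCc1ccoc1)C(=O)O[Si](C)(C)C(C)(C)C)ON1C(=O)c2ccccc2C1=O | intermediate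
19 | 1-methyl 7-(tert-butyldimethylsilyl) (2R,6S)-6-[3-(furan-3-yl)propyl]-2-(4-methylpent-3-en-1-yl)heptanedioate | COC(=O)[C@@H](CCC=C(C)C)CCC[C@@H](CCCc1ccoc1)C(=O)O[Si](C)(C)C(C)(C)C | intermediate
20 | (2S,6R)-2-[3-(furan-3-yl)propyl]-6-(methoxycarbonyl)-10-methylundec-9-enoic acid | COC(=O)[C@@H](CCC=C(C)C)CCC[C@@H](CCCc1ccoc1)C(=O)O | target

**Step count and risks**
Total step count: 8. Longest linear sequence: 5 (steps 1, 2, 3, 4, 8).

Three steps most likely to fail:

Step 8 (the new coupling; risks are homocoupling of either electrophile and reduction of the radical). The fallback uses known chemistry, sets out from 17 and 18 and returns at 19, and so at 20. Bromide 17 is stirred with zinc dust and LiCl in THF at 50 °C to give [(3S)-3-(methoxycarbonyl)-7-methyloct-6-en-1-yl]zinc bromide F1. F1 is coupled with silyl ester 18 (made from 11 as in step 8) under NiCl2(glyme)/4,4′-di-tert-butyl-2,2′-bipyridine in THF/DMF at room temperature, the established thermal decarboxylative alkyl–alkyl Negishi coupling of redox-active esters. A pre-formed organozinc nucleophile thus replaces the electrochemical sorting of two electrophiles; acidic work-up hydrolyses 19 to 20.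

Step 4 (the anhydride may open partly at the branched carbonyl). The fallback sets out from 8 and returns at 20, with the branched carboxyl blocked before the second one exists. The dried salt 8 is alkylated with 2-(trimethylsilyl)ethoxymethyl chloride in DMF to [2-(trimethylsilyl)ethoxy]methyl (2R)-5-(furan-3-yl)-2-(2-hydroxyethyl)pentanoate F2. TEMPO/PhI(OAc)2 gives (3R)-6-(furan-3-yl)-3-({[2-(trimethylsilyl)ethoxy]methoxy}carbonyl)hexanoic acid F3. DIC and N-hydroxyphthalimide give the single redox-active ester 4-(1,3-dioxoisoindol-2-yl) 1-{[2-(trimethylsilyl)ethoxy]methyl} (2R)-2-[3-(furan-3-yl)propyl]butanedioate F4. Coupling with 17 as in step 8 (no silylation) gives the [2-(trimethylsilyl)ethoxy]methyl ester of 20 F5, and MgBr2(OEt2) in CH2Cl2 frees the acid to give 20.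

Step 2 (electron-rich, volatile 3-bromofuran in the deoxygenative arylation). The fallback sets out from 4 and returns at 7, using a thermal two-electron cross-coupling instead of the photochemical radical route. I2, PPh3 and imidazole convert 4 into (3R)-3-(3-iodopropyl)oxolan-2-one F6. Zinc dust/LiCl in THF gives {3-[(3R)-2-oxooxolan-3-yl]propyl}zinc iodide F7. Negishi coupling with 5 under Pd(OAc)2/SPhos gives 7.

**Further compounds**
F1 | step 8 | [(3S)-3-(methoxycarbonyl)-7-methyloct-6-en-1-yl]zinc bromide | COC(=O)[C@@H](CCC=C(C)C)CC[Zn]Br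
F2 | step 4 | [2-(trimethylsilyl)ethoxy]methyl (2R)-5-(furan-3-yl)-2-(2-hydroxyethyl)pentanoate | C[Si](C)(C)CCOCOC(=O)[C@@H](CCO)CCCc1ccoc1
F3 | step 4 | (3R)-6-(furan-3-yl)-3-({[2-(trimethylsilyl)ethoxy]methoxy}carbonyl)hexanoic acid | C[Si](C)(C)CCOCOC(=O)[C@@H](CC(=O)O)CCCc1ccoc1
F4 | step 4 | 4-(1,3-dioxoisoindol-2-yl) 1-{[2-(trimethylsilyl)ethoxy]methyl} (2R)-2-[3-(furan-3-yl)propyl]butanedioate | C[Si](C)(C)CCOCOC(=O)[C@@H](CC(=O)ON1C(=O)c2ccccc2C1=O)CCCc1ccoc1
F5 | step 4 | [2-(trimethylsilyl)ethoxy]methyl ester of 20 | COC(=O)[C@@H](CCC=C(C)C)CCC[C@@H](CCCc1ccoc1)C(=O)OCOCC[Si](C)(C)C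
F6 | step 2 | (3R)-3-(3-iodopropyl)oxolan-2-one | O=C1OCC[C@H]1CCCI
F7 | step 2 | {3-[(3R)-2-oxooxolan-3-yl]propyl}zinc iodide | O=C1OCC[C@H]1CCC[Zn]I
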